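**Retrosynthetic overview**
1. Target 23 ⇐ triol 20 (anisoylation, then acetylation) ⇐ diketone 19, whose two secondary carbinols are set by hydride delivery from the tertiary OH.
2. Seven-membered ring (closed second): farnesane C1–C7 bond, by an aluminium-chelate-directed intramolecular allylsilane–enone cyclisation (16 → 18) that also sets the quaternary methyl centre and the trans ring fusion.
3. Five-membered ring (closed first): farnesane C6–C10 bond, by methylcuprate addition to ynone 14 with aldol capture by the isopropyl ketone (14 → 16).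
4. These are the two C–C bonds closed in the presumed biogenesis of daucanes; they are made with polar reactivity because oxygen sits next to both ring-fusion carbons, which rules out free cations there.
5. 14 ⇐ acid 6 (hydrosilylation, Johnson–Claisen) + alkynol 10 (proline aldol) by acyl Sonogashira coupling.

Assumption: the presumed biosynthesis is farnesyl/nerolidyl diphosphate → daucyl cation through C1–C7 and C6–C10 bond formation (farnesane numbering, used only for these two bonds), then water capture and later oxidation/acylation; compounds 5, 6 and 11 are racemic and 13–16 are 1:1 mixtures at the silicon-bearing carbon, which becomes sp2 in step 8.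

**Step 1**
Reactants: 1 but-2-yn-1-ol
Product: 2 (E)-3-[dimethyl(phenyl)silyl]but-2-en-1-ol
Conditions: PhMe2SiH (1.2 equiv), PtCl2 (1 mol %), XPhos (2 mol %), THF, 50 °C
Reagents that add atoms: dimethylphenylsilane, C[SiH](C)c1ccccc1
Why: Hydroxyl-controlled Pt-catalysed syn-hydrosilylation of a propargylic alcohol puts silicon on the alkyne carbon remote from the OH and gives the E-vinylsilane; no stereocentre is formed.

**Step 2**
Reactants: 2 (E)-3-[dimethyl(phenyl)silyl]but-2-en-1-ol; 3 triethyl orthoacetate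
Product: 5 racemic ethyl 3-[dimethyl(phenyl)silyl]-3-methylpent-4-enoate, via ketene acetal 4 (not isolated)
Conditions: MeC(OEt)3 (5 equiv), EtCO2H (5 mol %), 140 °C, EtOH distilled off
Reagents that add atoms: none
Why: Johnson–Claisen rearrangement: the mixed ketene acetal undergoes a chair [3,3] shift that forms the new C–C bond at the silicon-bearing alkene carbon and so gives the tertiary allylsilane; its stereocentre is left racemic because step 8 destroys it.

**Step 3**
Reactants: 5 racemic ethyl 3-[dimethyl(phenyl)silyl]-3-methylpent-4-enoate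
Product: 6 racemic 3-[dimethyl(phenyl)silyl]-3-methylpent-4-enoic acid
Conditions: LiOH·H2O, THF/MeOH/H2O, 40 °C; 1 M HCl to pH 4, 0 °C
Reagents that add atoms: lithium hydroxide, [Li+].[OH-]
Why: Saponification (BAc2 ester hydrolysis); the allylsilane tolerates base and brief cold dilute acid.

**Step 4**
Reactants: 7 3-methylbutan-2-one; 8 3-(trimethylsilyl)prop-2-ynal
Product: 9 (5R)-5-hydroxy-2-methyl-7-(trimethylsilyl)hept-6-yn-3-one
Conditions: L-proline (30 mol %), DMSO/7 4:1, 4 °C
Reagents that add atoms: none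
Why: Proline-catalysed direct aldol (List–Barbas): the enamine forms on the methyl side of the ketone and attacks the Re face of the non-enolisable ynal through the acid-bridged Houk–List transition state, giving the R carbinol (same sense as with aryl aldehydes); the ee is not known for this substrate pair and is to be raised at triol 20 by recrystallisation.

**Step 5**
Reactants: 9 (5R)-5-hydroxy-2-methyl-7-(trimethylsilyl)hept-6-yn-3-one
Product: 10 (5R)-5-hydroxy-2-methylhept-6-yn-3-one
Conditions: K2CO3 (0.2 equiv), MeOH, 0 °C, 20 min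
Reagents that add atoms: none
Why: Base-catalysed methanolysis of the alkynyl C–Si bond (protodesilylation) is fast under conditions too mild for retro-aldol or elimination; the stereocentre is untouched.

**Step 6**
Reactants: 6 racemic 3-[dimethyl(phenyl)silyl]-3-methylpent-4-enoic acid; 10 (5R)-5-hydroxy-2-methylhept-6-yn-3-one
Product: 14 (5R)-10-[dimethyl(phenyl)silyl]-5-hydroxy-2,10-dimethyldodec-11-en-6-yne-3,8-dione, via acid chloride 11 (not isolated), via silyl ether 12 (not isolated), via silylated ynone 13 (not isolated)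
Conditions: 6, Me2C=C(Cl)NMe2, CH2Cl2, 0 °C; 10, TMSCl, Et3N, THF, 0 °C; mix, PdCl2(PPh3)2 (2 mol %), CuI (4 mol %), Et3N, rt; aq. citric acid, MeOH
Reagents that add atoms: none
Why: Acyl Sonogashira coupling (copper acetylide with the acyl chloride) gives the ynone; the neutral Ghosez chlorination spares the allylsilane and the transient O-TMS group prevents ester formation; no stereocentre is made.

**Step 7**
Reactants: 14 (5R)-10-[dimethyl(phenyl)silyl]-5-hydroxy-2,10-dimethyldodec-11-en-6-yne-3,8-dione
Product: 16 1-[(3R,5R)-3,5-dihydroxy-2-methyl-5-(propan-2-yl)cyclopent-1-en-1-yl]-3-[dimethyl(phenyl)silyl]-3-methylpent-4-en-1-one, via allenolate 15 (not isolated)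
Conditions: Me2CuLi (3 equiv), Et2O/THF, −78 → −30 °C; aq. NH4Cl/NH3
Reagents that add atoms: lithium dimethylcuprate, [Li+].C[Cu-]C
Why: Michael-initiated ring closure: cuprate 1,4-addition to the ynone delivers the C-methyl group and the allenolate carbon then adds to the isopropyl ketone (five-membered ring, farnesane C6–C10 bond); the lithium alkoxide of the R carbinol chelates the ketone oxygen, so the new tertiary alkoxide forms cis to it, which sets the 5R centre.

**Step 8**
Reactants: 16 1-[(3R,5R)-3,5-dihydroxy-2-methyl-5-(propan-2-yl)cyclopent-1-en-1-yl]-3-[dimethyl(phenyl)silyl]-3-methylpent-4-en-1-one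
Product: 18 (1R,3R,3aR,8aR)-1,3-dihydroxy-6,8a-dimethyl-3-(propan-2-yl)-2,3,3a,5,8,8a-hexahydroazulen-4(1H)-one, via aluminium enolate 17 (not isolated)
Conditions: EtAlCl2 (3.2 equiv), CH2Cl2, −78 → −20 °C; MeOH, −78 °C; aq. Rochelle salt
Reagents that add atoms: none
Why: Proposed new method: EtAlCl2 turns both hydroxyls into aluminium alkoxides on the same (β) face with loss of ethane, and the tertiary one chelates the ketone oxygen, which activates the tetrasubstituted enone and turns the acyl chain toward its β-carbon, so the allylsilane terminus adds from the free α face anti to both alkoxides (seven-membered ring, farnesane C1–C7 bond, quaternary methyl centre, loss of silicon leaves the ring alkene), and the chelated enolate is then protonated on that same α face to give the trans ring fusion, which is also the more stable epimer (ketone cis to the tertiary oxygen, away from isopropyl); the closest known reactions are Majetich-type Lewis-acid intramolecular Hosomi–Sakurai cycloheptannulations and the anti addition to 4-oxygenated cyclopentenones.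

**Step 9**
Reactants: 18 (1R,3R,3aR,8aR)-1,3-dihydroxy-6,8a-dimethyl-3-(propan-2-yl)-2,3,3a,5,8,8a-hexahydroazulen-4(1H)-one
Product: 19 (3R,3aR,8aR)-3-hydroxy-6,8a-dimethyl-3-(propan-2-yl)-3,3a,5,8-tetrahydroazulene-1,4(2H,8aH)-dione
Conditions: Dess–Martin periodinane, NaHCO3, CH2Cl2, 0 °C
Reagents that add atoms: none
Why: Dess–Martin oxidation removes the secondary carbinol that served as the stereochemical relay (the tertiary alcohol cannot react and the buffer avoids β-elimination), so that this centre can be reset from the opposite face in step 10.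

**Step 10**
Reactants: 19 (3R,3aR,8aR)-3-hydroxy-6,8a-dimethyl-3-(propan-2-yl)-3,3a,5,8-tetrahydroazulene-1,4(2H,8aH)-dione
Product: 20 (1S,3R,3aS,4S,8aR)-6,8a-dimethyl-3-(propan-2-yl)-1,2,3,3a,4,5,8,8a-octahydroazulene-1,3,4-triol
Conditions: Me4NBH(OAc)3 (8 equiv), MeCN/AcOH 1:1, −30 → 0 °C
Reagents that add atoms: none
Why: Evans–Saksena hydroxyl-directed reduction: the tertiary 3-OH exchanges onto boron and delivers hydride intramolecularly to the β face of each of the two β-keto groups, which gives the 1,3-anti carbinols 1S and 4S (both OH α).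

**Step 11**
Reactants: 20 (1S,3R,3aS,4S,8aR)-6,8a-dimethyl-3-(propan-2-yl)-1,2,3,3a,4,5,8,8a-octahydroazulene-1,3,4-triol; 21 4-methoxybenzoyl chloride
Product: 22 (1S,3R,3aS,4S,8aR)-1,3-dihydroxy-6,8a-dimethyl-3-(propan-2-yl)-1,2,3,3a,4,5,8,8a-octahydroazulen-4-yl 4-methoxybenzoate
Conditions: 21 (1.05 equiv), pyridine, DMAP (5 mol %), CH2Cl2, −20 → 0 °C
Reagents that add atoms: none
Why: DMAP-catalysed acylation under steric control is expected to take the 4-OH (flanked by CH and CH2) ahead of the neopentyl 1-OH next to the quaternary carbon and the tertiary 3-OH, by analogy with the 6-O-acylation of jaeschkeanadiol; no stereocentre changes.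

**Step 12**
Reactants: 22 (1S,3R,3aS,4S,8aR)-1,3-dihydroxy-6,8a-dimethyl-3-(propan-2-yl)-1,2,3,3a,4,5,8,8a-octahydroazulen-4-yl 4-methoxybenzoate
Product: 23 (1S,3R,3aS,4S,8aR)-1-acetoxy-3-hydroxy-6,8a-dimethyl-3-(propan-2-yl)-1,2,3,3a,4,5,8,8a-octahydroazulen-4-yl 4-methoxybenzoate (CNP0171090.1)
Conditions: Ac2O, DMAP, pyridine, rt
Reagents that add atoms: acetic anhydride, CC(=O)OC(C)=O
Why: Steglich-type acetylation of the remaining secondary alcohol with the small acetyl donor; the tertiary 3-OH is inert at room temperature and its trans relation to the 1-oxygen excludes acyl migration.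

**Compound list**
1 | but-2-yn-1-ol | CC#CCO | starting material
2 | (E)-3-[dimethyl(phenyl)silyl]but-2-en-1-ol | OC/C=C(\C)[Si](C)(C)c1ccccc1 | intermediate
3 | triethyl orthoacetate | CCOC(C)(OCC)OCC | starting material
4 | (E)-1-ethoxy-1-{[3-(dimethyl(phenyl)silyl)but-2-en-1-yl]oxy}ethene (ketene acetal) | C=C(OCC)OC/C=C(\C)[Si](C)(C)c1ccccc1 | intermediate (not isolated)
5 | ethyl 3-[dimethyl(phenyl)silyl]-3-methylpent-4-enoate (racemic) | CCOC(=O)CC(C)(C=C)[Si](C)(C)c1ccccc1 | intermediate
6 | 3-[dimethyl(phenyl)silyl]-3-methylpent-4-enoic acid (racemic) | OC(=O)CC(C)(C=C)[Si](C)(C)c1ccccc1 | intermediate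
7 | 3-methylbutan-2-one | CC(C)C(C)=O | starting material
8 | 3-(trimethylsilyl)prop-2-ynal | C[Si](C)(C)C#CC=O | starting material
9 | (5R)-5-hydroxy-2-methyl-7-(trimethylsilyl)hept-6-yn-3-one | CC(C)C(=O)C[C@@H](O)C#C[Si](C)(C)C | intermediate
10 | (5R)-5-hydroxy-2-methylhept-6-yn-3-one | CC(C)C(=O)C[C@@H](O)C#C | intermediate
11 | 3-[dimethyl(phenyl)silyl]-3-methylpent-4-enoyl chloride (racemic) | ClC(=O)CC(C)(C=C)[Si](C)(C)c1ccccc1 | intermediate (not isolated)
12 | (5R)-2-methyl-5-[(trimethylsilyl)oxy]hept-6-yn-3-one | CC(C)C(=O)C[C@@H](O[Si](C)(C)C)C#C | intermediate (not isolated)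
13 | (5R)-10-[dimethyl(phenyl)silyl]-2,10-dimethyl-5-[(trimethylsilyl)oxy]dodec-11-en-6-yne-3,8-dione (1:1 at C10) | CC(C)C(=O)C[C@@H](O[Si](C)(C)C)C#CC(=O)CC(C)(C=C)[Si](C)(C)c1ccccc1 | intermediate (not isolated)
14 | (5R)-10-[dimethyl(phenyl)silyl]-5-hydroxy-2,10-dimethyldodec-11-en-6-yne-3,8-dione (1:1 at C10) | CC(C)C(=O)C[C@@H](O)C#CC(=O)CC(C)(C=C)[Si](C)(C)c1ccccc1 | intermediate
15 | dilithium (5R)-10-[dimethyl(phenyl)silyl]-2,6,10-trimethyl-3-oxododeca-6,7,11-triene-5,8-diolate (allenolate) | [Li+].[Li+].[O-]C(CC(C)(C=C)[Si](C)(C)c1ccccc1)=C=C(C)[C@H]([O-])CC(=O)C(C)C | intermediate (not isolated)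
16 | 1-[(3R,5R)-3,5-dihydroxy-2-methyl-5-(propan-2-yl)cyclopent-1-en-1-yl]-3-[dimethyl(phenyl)silyl]-3-methylpent-4-en-1-one (1:1 at the silyl-bearing carbon) | C=CC(C)(CC(=O)C1=C(C)[C@H](O)C[C@@]1(O)C(C)C)[Si](C)(C)c1ccccc1 | intermediate
17 | chloroaluminium chelate of the ring-fused enolate and tertiary alkoxide, with the secondary oxygen as its dichloroaluminium alkoxide (aluminium enolate) | CC1=CC[C@@]2(C)[C@H](O[Al](Cl)Cl)C[C@]3(C(C)C)O[Al](Cl)OC(C1)=C23 | intermediate (not isolated)
18 | (1R,3R,3aR,8aR)-1,3-dihydroxy-6,8a-dimethyl-3-(propan-2-yl)-2,3,3a,5,8,8a-hexahydroazulen-4(1H)-one | O=C1CC(C)=CC[C@@]2(C)[C@H](O)C[C@@](O)(C(C)C)[C@H]12 | intermediate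
19 | (3R,3aR,8aR)-3-hydroxy-6,8a-dimethyl-3-(propan-2-yl)-3,3a,5,8-tetrahydroazulene-1,4(2H,8aH)-dione | O=C1CC(C)=CC[C@@]2(C)C(=O)C[C@@](O)(C(C)C)[C@H]12 | intermediate
20 | (1S,3R,3aS,4S,8aR)-6,8a-dimethyl-3-(propan-2-yl)-1,2,3,3a,4,5,8,8a-octahydroazulene-1,3,4-triol | O[C@H]1CC(C)=CC[C@@]2(C)[C@@H](O)C[C@@](O)(C(C)C)[C@H]12 | intermediate
21 | 4-methoxybenzoyl chloride | COc1ccc(cc1)C(Cl)=O | starting material
22 | (1S,3R,3aS,4S,8aR)-1,3-dihydroxy-6,8a-dimethyl-3-(propan-2-yl)-1,2,3,3a,4,5,8,8a-octahydroazulen-4-yl 4-methoxybenzoate | COc1ccc(C(=O)O[C@H]2CC(C)=CC[C@@]3(C)[C@@H](O)C[C@@](O)(C(C)C)[C@H]23)cc1 | intermediate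
23 | (1S,3R,3aS,4S,8aR)-1-acetoxy-3-hydroxy-6,8a-dimethyl-3-(propan-2-yl)-1,2,3,3a,4,5,8,8a-octahydroazulen-4-yl 4-methoxybenzoate | COc1ccc(C(=O)O[C@H]2CC(C)=CC[C@@]3(C)[C@@H](OC(C)=O)C[C@@](O)(C(C)C)[C@H]23)cc1 | target

**Step count and risks**
Total: 12 steps. Longest linear sequence: 10 steps (steps 1–3 and 6–12).

The three steps most likely to fail:

Step 7. The allenolate may be protonated instead of closing onto the hindered ketone, the lithium aldolate may undergo retro-aldol, or the chelation control may be incomplete (any trans-diol becomes the wrong enantiomer after step 9). The fallback sets out from 14. Methylcuprate is added as before but the allenolate is quenched with iodine at −78 °C to give (5R,6Z)-10-[dimethyl(phenyl)silyl]-5-hydroxy-7-iodo-2,6,10-trimethyldodeca-6,11-diene-3,8-dione F1. The ring is then closed by an intramolecular Nozaki–Hiyama–Kishi reaction (CrCl2, cat. NiCl2, DMF), in which the vinyl-chromium adds to the chromium-chelated isopropyl ketone. This comes back to the route at 16.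

Step 8. The closure has to build a quaternary centre on a tetrasubstituted, poorly conjugated enone in a seven-membered ring. Protodesilylation or 1,2-addition may compete, and the α-face protonation that gives the trans fusion is argued, not proven. The fallback sets out from 16. The allylic secondary alcohol is oxidised with MnO2 to the doubly activated ene-dione (4R)-3-{3-[dimethyl(phenyl)silyl]-3-methylpent-4-enoyl}-4-hydroxy-2-methyl-4-(propan-2-yl)cyclopent-2-en-1-one F2. This is cyclised through the trichlorotitanium chelate of its tertiary alkoxide (TiCl4, 2,6-di-tert-butyl-4-methylpyridine, CH2Cl2, −78 °C), which activates only the side-chain carbonyl and again blocks the β face. The product is diketone 19, where the route resumes (step 9 is then not needed).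

Step 11. Both secondary hydroxyls of 20 are hindered and the preference for the 4-OH may be too small. The fallback sets out from 18 and separates the two oxygens in time. Directed reduction of 18 (Me4NBH(OAc)3) gives (1R,3R,3aS,4S,8aR)-6,8a-dimethyl-3-(propan-2-yl)-1,2,3,3a,4,5,8,8a-octahydroazulene-1,3,4-triol F3, whose 1-OH is cis to the angular methyl and much more shielded. Anisoylation then gives (1R,3R,3aS,4S,8aR)-1,3-dihydroxy-6,8a-dimethyl-3-(propan-2-yl)-1,2,3,3a,4,5,8,8a-octahydroazulen-4-yl 4-methoxybenzoate F4. Dess–Martin oxidation gives (3R,3aS,4S,8aR)-3-hydroxy-6,8a-dimethyl-1-oxo-3-(propan-2-yl)-1,2,3,3a,4,5,8,8a-octahydroazulen-4-yl 4-methoxybenzoate F5, and a second directed reduction returns to the route at 22.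

**Further compounds**
F1 | step 7 | (5R,6Z)-10-[dimethyl(phenyl)silyl]-5-hydroxy-7-iodo-2,6,10-trimethyldodeca-6,11-diene-3,8-dione | CC(C)C(=O)C[C@@H](O)/C(C)=C(\I)C(=O)CC(C)(C=C)[Si](C)(C)c1ccccc1
F2 | step 8 | (4R)-3-{3-[dimethyl(phenyl)silyl]-3-methylpent-4-enoyl}-4-hydroxy-2-methyl-4-(propan-2-yl)cyclopent-2-en-1-one | C=CC(C)(CC(=O)C1=C(C)C(=O)C[C@@]1(O)C(C)C)[Si](C)(C)c1ccccc1
F3 | step 11 | (1R,3R,3aS,4S,8aR)-6,8a-dimethyl-3-(propan-2-yl)-1,2,3,3a,4,5,8,8a-octahydroazulene-1,3,4-triol | O[C@H]1CC(C)=CC[C@@]2(C)[C@H](O)C[C@@](O)(C(C)C)[C@H]12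
F4 | step 11 | (1R,3R,3aS,4S,8aR)-1,3-dihydroxy-6,8a-dimethyl-3-(propan-2-yl)-1,2,3,3a,4,5,8,8a-octahydroazulen-4-yl 4-methoxybenzoate | COc1ccc(C(=O)O[C@H]2CC(C)=CC[C@@]3(C)[C@H](O)C[C@@](O)(C(C)C)[C@H]23)cc1
F5 | step 11 | (3R,3aS,4S,8aR)-3-hydroxy-6,8a-dimethyl-1-oxo-3-(propan-2-yl)-1,2,3,3a,4,5,8,8a-octahydroazulen-4-yl 4-methoxybenzoate | COc1ccc(C(=O)O[C@H]2CC(C)=CC[C@@]3(C)C(=O)C[C@@](O)(C(C)C)[C@H]23)cc1
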